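**Plan**
Numbering: ring O1–O2–C3–C4–C5–C6; side chain C2 (CHMe) and C1 (ester carbon) on C3; homofarnesyl chain C1′–C13′ on C6.
Retrosynthesis, in order: C1 ester from a silyl-protected primary alcohol; C6–CH3 (methyl delivered to a peroxycarbenium ion of a 6-methoxy-1,2-dioxane); O2–C3 (invertive SN2 of a hydroperoxyketal on a C3 mesylate); C6–C1′ (homofarnesyllithium plus a γ-lactone).
Enabling feature: C3 (on O2) and C6 (on O1) are 1,4-related oxygen-bearing ring carbons, so O–C3–C4–C5–C6(=O) can be stored as a γ-butyrolactone, a ring absent from the target, whose acyl carbon C6 accepts the C1′ carbanion. The C1′H2–C2′H2–C3′H=C4′ unit is the terminal hydroboration product of the farnesal-derived 1,3-diene.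
Forward: lactone and chain are joined to a γ-hydroxy ketone, which is mesylated and peroxyketalised; the only ring, the 1,2-dioxane, then closes by O2–C3 bond formation, followed by C6 methylation and C1 oxidation and esterification.
Stereochemistry: C2 and C3 come from a reagent-controlled anti-crotylboration, with C3 made as R and inverted to S at ring closure. C6 comes from axial delivery of methyl cis to the equatorial C3 substituent, which is why the chain is installed first and the methyl last (the reverse order would be expected to give the C6 epimer). Alkene geometry comes from (2E,6E)-farnesol.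

Key step: step 8

**Step 1**
Reactants: 1 methyl 4-oxobutanoate
Product: 3 (5R)-5-[(2S)-but-3-en-2-yl]oxolan-2-one, via hydroxy ester 2 (not isolated)
Conditions: trans-2-butene, n-BuLi, KOt-Bu, THF, −78 to −45 °C; (−)-Ipc2BOMe, −78 °C; BF3·OEt2; then 1, −78 °C; NaOH, H2O2; TsOH (cat.), CH2Cl2, rt
Reagents that add atoms: trans-2-butene, C/C=C/C
Why: Brown crotylboration through a closed chair transition state, in which the E-crotyl geometry gives the anti C2/C3 relationship and the Ipc groups of the (+)-α-pinene series direct attack to the Si face of the aldehyde, so that C3 is formed as the R carbinol (to be inverted in step 11) and C2 with its final spatial arrangement, after which the γ-hydroxy ester lactonises under acid.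

**Step 2**
Reactants: 3 (5R)-5-[(2S)-but-3-en-2-yl]oxolan-2-one
Product: 5 (5R)-5-[(2S)-1-hydroxypropan-2-yl]oxolan-2-one, via ozonide 4 (not isolated)
Conditions: O3, CH2Cl2, −78 °C; then NaBH4, MeOH, −78 to 0 °C
Reagents that add atoms: ozone, [O-][O+]=O
Why: Reductive ozonolysis of the only alkene turns the vinyl group into the primary alcohol C1, the ozonide being reduced cold so that the C2 stereocentre does not epimerise through a free aldehyde and the lactone is not reduced.

**Step 3**
Reactants: 5 (5R)-5-[(2S)-1-hydroxypropan-2-yl]oxolan-2-one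
Product: 6 (5R)-5-[(2S)-1-[(tert-butyldiphenylsilyl)oxy]propan-2-yl]oxolan-2-one
Conditions: TBDPSCl, imidazole, DMF, rt
Reagents that add atoms: tert-butyldiphenylsilyl chloride, CC(C)(C)[Si](Cl)(c1ccccc1)c1ccccc1
Why: Standard silylation of a primary alcohol, the tert-butyldiphenylsilyl ether being chosen because it should withstand the organolithium, the Lewis acids and the base of the later steps.

**Step 4**
Reactants: 7 (2E,6E)-3,7,11-trimethyldodeca-2,6,10-trien-1-ol (farnesol)
Product: 8 (2E,6E)-3,7,11-trimethyldodeca-2,6,10-trienal (farnesal)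
Conditions: MnO2, CH2Cl2, rt
Reagents that add atoms: none
Why: Chemoselective allylic oxidation with MnO2 should give the enal without isomerising the 2,3-alkene.

**Step 5**
Reactants: 8 (2E,6E)-3,7,11-trimethyldodeca-2,6,10-trienal
Product: 9 (3E,7E)-4,8,12-trimethyltrideca-1,3,7,11-tetraene
Conditions: Ph3PCH3Br, KOt-Bu, THF, 0 °C
Reagents that add atoms: methyltriphenylphosphonium bromide, C[P+](c1ccccc1)(c1ccccc1)c1ccccc1.[Br-]
Why: Wittig methylenation of the enal by 1,2-addition of the unstabilised ylide gives the terminal 1,3-diene and leaves the trisubstituted alkenes and the E geometry at C3′=C4′ untouched.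

**Step 6**
Reactants: 9 (3E,7E)-4,8,12-trimethyltrideca-1,3,7,11-tetraene
Product: 11 (3E,7E)-4,8,12-trimethyltrideca-3,7,11-trien-1-ol (homofarnesol), via alkylborane 10 (not isolated)
Conditions: 9-BBN, THF, 0 °C to rt; then NaOH, H2O2, 0 °C
Reagents that add atoms: hydrogen peroxide, OO
Why: Hydroboration–oxidation in which the bulky 9-BBN adds only to the monosubstituted terminal alkene of the diene with boron on C1′, so that C1′–C2′ becomes saturated while the E-trisubstituted C3′=C4′ alkene is kept.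

**Step 7**
Reactants: 11 (3E,7E)-4,8,12-trimethyltrideca-3,7,11-trien-1-ol
Product: 12 (3E,7E)-1-iodo-4,8,12-trimethyltrideca-3,7,11-triene (homofarnesyl iodide)
Conditions: I2, PPh3, imidazole, CH2Cl2, 0 °C
Reagents that add atoms: iodine, II
Why: Appel-type iodination converts the primary alcohol into the iodide by SN2 displacement of the oxyphosphonium ion under neutral conditions that should not isomerise the alkenes.

**Step 8**
Reactants: 12 (3E,7E)-1-iodo-4,8,12-trimethyltrideca-3,7,11-triene; 6 (5R)-5-[(2S)-1-[(tert-butyldiphenylsilyl)oxy]propan-2-yl]oxolan-2-one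
Product: 14 (2S,3R,9E,13E)-1-[(tert-butyldiphenylsilyl)oxy]-3-hydroxy-2,10,14,18-tetramethylnonadeca-9,13,17-trien-6-one, via homofarnesyllithium 13 (not isolated)
Conditions: t-BuLi (2.0 equiv), Et2O/pentane, −78 °C; then 6, THF, −78 °C; AcOH, −78 °C
Reagents that add atoms: none
Why: Iodine–lithium exchange gives the primary homoallylic alkyllithium 13, which should not cyclise because its nearest alkene (C3′=C4′) could only close a three-membered ring. Its carbanionic C1′ adds to the lactone carbonyl C6 (nucleophilic acyl addition) and the tetrahedral lithium lactolate is stable at −78 °C, so a second addition is held back until the cold acetic acid quench releases the γ-hydroxy ketone; the closest known reaction type is the mono-addition of organolithiums to γ-butyrolactones. The event is possible because O2-bearing C3 and O1-bearing C6 are 1,4-related, so that the lactone ring O–C3–C4–C5–C6(=O), absent from the target, stores C6 as an acyl electrophile; its opening forms the C6–C1′ bond and at the same stroke uncovers the C6 ketone needed for peroxyketalisation and the free C3 hydroxyl needed for activation. No ring is closed (one is opened) and no stereocentre is created, and C2 and C3 are carried through unchanged because neither is α to the carbonyl. The step needs mono-addition and attack at the carbonyl in preference to enolisation, which the low temperature, the exact stoichiometry of t-BuLi and the cold quench should secure, while the silyl ether and the three trisubstituted alkenes are inert.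

**Step 9**
Reactants: 14 (2S,3R,9E,13E)-1-[(tert-butyldiphenylsilyl)oxy]-3-hydroxy-2,10,14,18-tetramethylnonadeca-9,13,17-trien-6-one
Product: 15 (2S,3R,9E,13E)-1-[(tert-butyldiphenylsilyl)oxy]-2,10,14,18-tetramethyl-6-oxononadeca-9,13,17-trien-3-yl methanesulfonate
Conditions: MsCl, Et3N, CH2Cl2, −20 °C
Reagents that add atoms: methanesulfonyl chloride, CS(=O)(=O)Cl
Why: Sulfonylation of the secondary alcohol with retention (the C3–O bond is not broken) turns the oxygen on C3 into the leaving group for the invertive ring closure, the open hydroxy ketone rather than the minor lactol being trapped.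

**Step 10**
Reactants: 15 (2S,3R,9E,13E)-1-[(tert-butyldiphenylsilyl)oxy]-2,10,14,18-tetramethyl-6-oxononadeca-9,13,17-trien-3-yl methanesulfonate
Product: 16 (2S,3R,6RS,9E,13E)-1-[(tert-butyldiphenylsilyl)oxy]-6-hydroperoxy-6-methoxy-2,10,14,18-tetramethylnonadeca-9,13,17-trien-3-yl methanesulfonate
Conditions: urea·H2O2, Sc(OTf)3 (10 mol %), MeOH, rt
Reagents that add atoms: hydrogen peroxide (as its urea adduct), OO; methanol, CO
Why: Lewis-acid-catalysed hydroperoxyketalisation of the ketone by H2O2 and methanol gives the α-methoxy hydroperoxide at C6 as both epimers, which is of no consequence because C6 is ionised again in step 12, while the isolated alkenes and the mesylate should be inert to H2O2 in the absence of a metal-oxo catalyst.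

**Step 11**
Reactants: 16 (2S,3R,6RS,9E,13E)-1-[(tert-butyldiphenylsilyl)oxy]-6-hydroperoxy-6-methoxy-2,10,14,18-tetramethylnonadeca-9,13,17-trien-3-yl methanesulfonate
Product: 17 tert-butyl{(2S)-2-[(3S,6RS)-6-methoxy-6-[(3E,7E)-4,8,12-trimethyltrideca-3,7,11-trien-1-yl]-1,2-dioxan-3-yl]propoxy}diphenylsilane
Conditions: KOt-Bu (1.05 equiv), 18-crown-6, THF, 0 °C
Reagents that add atoms: none
Why: Intramolecular alkylation of the hydroperoxyketal anion (6-exo-tet SN2 by an α-effect nucleophile) closes the 1,2-dioxane through the O2–C3 bond with inversion, which converts the 3R mesylate into the 3S configuration of the target, and the bare minimum of base should spare the product from Kornblum–DeLaMare fragmentation at C3–H.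

**Step 12**
Reactants: 17 tert-butyl{(2S)-2-[(3S,6RS)-6-methoxy-6-[(3E,7E)-4,8,12-trimethyltrideca-3,7,11-trien-1-yl]-1,2-dioxan-3-yl]propoxy}diphenylsilane
Product: 18 tert-butyl{(2S)-2-[(3S,6R)-6-methyl-6-[(3E,7E)-4,8,12-trimethyltrideca-3,7,11-trien-1-yl]-1,2-dioxan-3-yl]propoxy}diphenylsilane
Conditions: AlMe3 (4 equiv), CH2Cl2, −78 to −40 °C; Rochelle salt work-up
Reagents that add atoms: trimethylaluminium, C[Al](C)C
Why: Proposed new method: AlMe3 should complex the ketal methoxy group (the most basic oxygen) and ionise C6 to a peroxycarbenium ion (C6=O1+) common to both epimers of 17, which adopts the half-chair with the C3 side chain pseudo-equatorial and takes up methyl along the axial trajectory of a chair-like transition state, so that the methyl ends axial and cis to the C3 substituent (6R) with the homofarnesyl chain equatorial; the closest known reaction types are the Lewis-acid-mediated allylation of 3-alkoxy-1,2-dioxanes through peroxycarbenium ions and the AlMe3 methylation of ketals and glycosyl fluorides through oxocarbenium ions, and the step needs C–C bond formation to outrun attack of the alane on the O–O bond, which the low temperature and the preferential complexation of the methoxy oxygen should favour.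

**Step 13**
Reactants: 18 tert-butyl{(2S)-2-[(3S,6R)-6-methyl-6-[(3E,7E)-4,8,12-trimethyltrideca-3,7,11-trien-1-yl]-1,2-dioxan-3-yl]propoxy}diphenylsilane
Product: 19 (2S)-2-[(3S,6R)-6-methyl-6-[(3E,7E)-4,8,12-trimethyltrideca-3,7,11-trien-1-yl]-1,2-dioxan-3-yl]propan-1-ol
Conditions: HF·pyridine, pyridine, THF, 0 °C to rt
Reagents that add atoms: none
Why: Fluoride-mediated desilylation under pyridine-buffered conditions frees the primary alcohol, and the dialkyl peroxide and the isolated alkenes should tolerate the buffered reagent.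

**Step 14**
Reactants: 19 (2S)-2-[(3S,6R)-6-methyl-6-[(3E,7E)-4,8,12-trimethyltrideca-3,7,11-trien-1-yl]-1,2-dioxan-3-yl]propan-1-ol
Product: 21 (2R)-2-[(3S,6R)-6-methyl-6-[(3E,7E)-4,8,12-trimethyltrideca-3,7,11-trien-1-yl]-1,2-dioxan-3-yl]propanoic acid, via aldehyde 20 (not isolated)
Conditions: TEMPO (cat.), PhI(OAc)2 (2.2 equiv), MeCN/H2O (pH 7 buffer), rt
Reagents that add atoms: water, O
Why: Oxoammonium (TEMPO/PhI(OAc)2) oxidation in aqueous acetonitrile takes the primary alcohol through the aldehyde hydrate to the acid under near-neutral conditions, which should avoid epimerisation at C2 and retro-oxa-Michael opening of the β-peroxy carbonyl compound.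

**Step 15**
Reactants: 21 (2R)-2-[(3S,6R)-6-methyl-6-[(3E,7E)-4,8,12-trimethyltrideca-3,7,11-trien-1-yl]-1,2-dioxan-3-yl]propanoic acid
Product: 22 methyl (2R)-2-[(3S,6R)-6-methyl-6-[(3E,7E)-4,8,12-trimethyltrideca-3,7,11-trien-1-yl]-1,2-dioxan-3-yl]propanoate
Conditions: TMSCHN2, MeOH/toluene, 0 °C
Reagents that add atoms: trimethylsilyldiazomethane, C[Si](C)(C)C=[N+]=[N-]
Why: Esterification with trimethylsilyldiazomethane methylates the acid without base, so the β-peroxy ester is not exposed to conditions for E1cB ring opening or C2 epimerisation.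

**Compound list**
1 | methyl 4-oxobutanoate | COC(=O)CCC=O | starting material
2 | methyl (4R,5S)-4-hydroxy-5-methylhept-6-enoate | C=C[C@H](C)[C@H](O)CCC(=O)OC | intermediate (not isolated)
3 | (5R)-5-[(2S)-but-3-en-2-yl]oxolan-2-one | C=C[C@H](C)[C@H]1CCC(=O)O1 | intermediate
4 | (5R)-5-[(1R)-1-(1,2,4-trioxolan-3-yl)ethyl]oxolan-2-one (ozonide; epimers at the trioxolane carbon) | C[C@@H](C1OCOO1)[C@H]2CCC(=O)O2 | intermediate (not isolated)
5 | (5R)-5-[(2S)-1-hydroxypropan-2-yl]oxolan-2-one | C[C@@H](CO)[C@H]1CCC(=O)O1 | intermediate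
6 | (5R)-5-[(2S)-1-[(tert-butyldiphenylsilyl)oxy]propan-2-yl]oxolan-2-one | C[C@@H](CO[Si](c1ccccc1)(c1ccccc1)C(C)(C)C)[C@H]2CCC(=O)O2 | intermediate
7 | (2E,6E)-3,7,11-trimethyldodeca-2,6,10-trien-1-ol (farnesol) | OC/C=C(\C)CC/C=C(\C)CCC=C(C)C | starting material
8 | (2E,6E)-3,7,11-trimethyldodeca-2,6,10-trienal (farnesal) | O=C/C=C(\C)CC/C=C(\C)CCC=C(C)C | intermediate
9 | (3E,7E)-4,8,12-trimethyltrideca-1,3,7,11-tetraene | C=C/C=C(\C)CC/C=C(\C)CCC=C(C)C | intermediate
10 | 9-[(3E,7E)-4,8,12-trimethyltrideca-3,7,11-trien-1-yl]-9-borabicyclo[3.3.1]nonane | B1(CC/C=C(\C)CC/C=C(\C)CCC=C(C)C)C2CCCC1CCC2 | intermediate (not isolated)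
11 | (3E,7E)-4,8,12-trimethyltrideca-3,7,11-trien-1-ol (homofarnesol) | OCC/C=C(\C)CC/C=C(\C)CCC=C(C)C | intermediate
12 | (3E,7E)-1-iodo-4,8,12-trimethyltrideca-3,7,11-triene (homofarnesyl iodide) | ICC/C=C(\C)CC/C=C(\C)CCC=C(C)C | intermediate
13 | [(3E,7E)-4,8,12-trimethyltrideca-3,7,11-trien-1-yl]lithium (homofarnesyllithium) | [Li]CC/C=C(\C)CC/C=C(\C)CCC=C(C)C | intermediate (not isolated)
14 | (2S,3R,9E,13E)-1-[(tert-butyldiphenylsilyl)oxy]-3-hydroxy-2,10,14,18-tetramethylnonadeca-9,13,17-trien-6-one | C[C@@H](CO[Si](c1ccccc1)(c1ccccc1)C(C)(C)C)[C@H](O)CCC(=O)CC/C=C(\C)CC/C=C(\C)CCC=C(C)C | intermediate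
15 | (2S,3R,9E,13E)-1-[(tert-butyldiphenylsilyl)oxy]-2,10,14,18-tetramethyl-6-oxononadeca-9,13,17-trien-3-yl methanesulfonate | C[C@@H](CO[Si](c1ccccc1)(c1ccccc1)C(C)(C)C)[C@H](OS(C)(=O)=O)CCC(=O)CC/C=C(\C)CC/C=C(\C)CCC=C(C)C | intermediate
16 | (2S,3R,6RS,9E,13E)-1-[(tert-butyldiphenylsilyl)oxy]-6-hydroperoxy-6-methoxy-2,10,14,18-tetramethylnonadeca-9,13,17-trien-3-yl methanesulfonate | C[C@@H](CO[Si](c1ccccc1)(c1ccccc1)C(C)(C)C)[C@H](OS(C)(=O)=O)CCC(OC)(OO)CC/C=C(\C)CC/C=C(\C)CCC=C(C)C | intermediate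
17 | tert-butyl{(2S)-2-[(3S,6RS)-6-methoxy-6-[(3E,7E)-4,8,12-trimethyltrideca-3,7,11-trien-1-yl]-1,2-dioxan-3-yl]propoxy}diphenylsilane | C[C@@H](CO[Si](c1ccccc1)(c1ccccc1)C(C)(C)C)[C@@H]2CCC(OC)(CC/C=C(\C)CC/C=C(\C)CCC=C(C)C)OO2 | intermediate
18 | tert-butyl{(2S)-2-[(3S,6R)-6-methyl-6-[(3E,7E)-4,8,12-trimethyltrideca-3,7,11-trien-1-yl]-1,2-dioxan-3-yl]propoxy}diphenylsilane | C[C@@H](CO[Si](c1ccccc1)(c1ccccc1)C(C)(C)C)[C@@H]2CC[C@@](C)(CC/C=C(\C)CC/C=C(\C)CCC=C(C)C)OO2 | intermediate
19 | (2S)-2-[(3S,6R)-6-methyl-6-[(3E,7E)-4,8,12-trimethyltrideca-3,7,11-trien-1-yl]-1,2-dioxan-3-yl]propan-1-ol | C[C@@H](CO)[C@@H]1CC[C@@](C)(CC/C=C(\C)CC/C=C(\C)CCC=C(C)C)OO1 | intermediate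
20 | (2R)-2-[(3S,6R)-6-methyl-6-[(3E,7E)-4,8,12-trimethyltrideca-3,7,11-trien-1-yl]-1,2-dioxan-3-yl]propanal | C[C@@H](C=O)[C@@H]1CC[C@@](C)(CC/C=C(\C)CC/C=C(\C)CCC=C(C)C)OO1 | intermediate (not isolated)
21 | (2R)-2-[(3S,6R)-6-methyl-6-[(3E,7E)-4,8,12-trimethyltrideca-3,7,11-trien-1-yl]-1,2-dioxan-3-yl]propanoic acid | C[C@@H](C(=O)O)[C@@H]1CC[C@@](C)(CC/C=C(\C)CC/C=C(\C)CCC=C(C)C)OO1 | intermediate
22 | methyl (2R)-2-[(3S,6R)-6-methyl-6-[(3E,7E)-4,8,12-trimethyltrideca-3,7,11-trien-1-yl]-1,2-dioxan-3-yl]propanoate | COC(=O)[C@H](C)[C@@H]1CC[C@@](C)(CC/C=C(\C)CC/C=C(\C)CCC=C(C)C)OO1 | target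

**Step count and risks**
Total step count: 15 (lactone arm steps 1–3, chain arm steps 4–7, steps 8–15 after the union).
Longest linear sequence: 12 steps (steps 4–15, from farnesol).

Steps most likely to fail:

Step 12. The alane may attack or reductively cleave the O–O bond, the Lewis acid may trigger Hock-type fragmentation instead of ionisation at C6, or methyl may be delivered within a tight ion pair from the equatorial side and erode the facial selectivity. The fallback uses known chemistry and sets out from 15. Wittig methylenation (Ph3PCH3Br, KHMDS, THF, −78 to 0 °C) should give (2S,3R,9E,13E)-1-[(tert-butyldiphenylsilyl)oxy]-2,10,14,18-tetramethyl-6-methylidenenonadeca-9,13,17-trien-3-yl methanesulfonate F1. Mukaiyama–Isayama peroxidation (Co(acac)2 cat., O2, Et3SiH, 1,2-dichloroethane, stopped at partial conversion because the 1,1-disubstituted alkene is expected to react faster than the trisubstituted ones) should give (2S,3R,6RS,9E,13E)-1-[(tert-butyldiphenylsilyl)oxy]-2,6,10,14,18-pentamethyl-6-[(triethylsilyl)peroxy]nonadeca-9,13,17-trien-3-yl methanesulfonate F2. K2CO3 in MeOH should remove the peroxysilyl group to give (2S,3R,6RS,9E,13E)-1-[(tert-butyldiphenylsilyl)oxy]-6-hydroperoxy-2,6,10,14,18-pentamethylnonadeca-9,13,17-trien-3-yl methanesulfonate F3. KOt-Bu with 18-crown-6 should then close the ring by the same invertive 6-exo-tet alkylation as in step 11, to give 18 together with tert-butyl{(2S)-2-[(3S,6S)-6-methyl-6-[(3E,7E)-4,8,12-trimethyltrideca-3,7,11-trien-1-yl]-1,2-dioxan-3-yl]propoxy}diphenylsilane F4, from which 18 is separated by chromatography. The route is rejoined at 18. This fallback gives up the control of C6.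

Step 11. E2 elimination of the hindered secondary mesylate or base-induced fragmentation of the peroxide may compete with substitution. The fallback replaces the basic closure by a silver-assisted one and sets out from 14. Mitsunobu inversion (4-nitrobenzoic acid, PPh3, DIAD) should give (2S,3S,9E,13E)-1-[(tert-butyldiphenylsilyl)oxy]-2,10,14,18-tetramethyl-6-oxononadeca-9,13,17-trien-3-yl 4-nitrobenzoate F5. Methanolysis (K2CO3, MeOH) should give (2S,3S,9E,13E)-1-[(tert-butyldiphenylsilyl)oxy]-3-hydroxy-2,10,14,18-tetramethylnonadeca-9,13,17-trien-6-one F6. Invertive iodination (I2, PPh3, imidazole) should give (2S,3R,9E,13E)-1-[(tert-butyldiphenylsilyl)oxy]-3-iodo-2,10,14,18-tetramethylnonadeca-9,13,17-trien-6-one F7. Hydroperoxyketalisation as in step 10 should give tert-butyl{[(2S,3R,6RS,9E,13E)-6-hydroperoxy-3-iodo-6-methoxy-2,10,14,18-tetramethylnonadeca-9,13,17-trien-1-yl]oxy}diphenylsilane F8. A silver salt (Ag2O or AgOCOCF3, CH2Cl2) should then assist the invertive 6-exo closure without base. The three inversions at C3 add up to the same result as step 11, and the route is rejoined at 17.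

Step 8. Over-addition to a tertiary alcohol, enolisation of the lactone, or collapse of the lactolate before the quench may lower the yield of the union. The fallback sets out from 6. Aminolysis with MeNH(OMe)·HCl and AlMe3 should give (4R,5S)-6-[(tert-butyldiphenylsilyl)oxy]-4-hydroxy-N-methoxy-N,5-dimethylhexanamide F9. Silylation (TESCl, imidazole) should give (4R,5S)-6-[(tert-butyldiphenylsilyl)oxy]-N-methoxy-N,5-dimethyl-4-[(triethylsilyl)oxy]hexanamide F10. Addition of 13, whose chelated tetrahedral adduct cannot take up a second equivalent, should give (2S,3R,9E,13E)-1-[(tert-butyldiphenylsilyl)oxy]-2,10,14,18-tetramethyl-3-[(triethylsilyl)oxy]nonadeca-9,13,17-trien-6-one F11. PPTS in MeOH should remove the triethylsilyl group selectively, and the route is rejoined at 14.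

**Further compounds**
F1 | step 12 | (2S,3R,9E,13E)-1-[(tert-butyldiphenylsilyl)oxy]-2,10,14,18-tetramethyl-6-methylidenenonadeca-9,13,17-trien-3-yl methanesulfonate | C[C@@H](CO[Si](c1ccccc1)(c1ccccc1)C(C)(C)C)[C@H](OS(C)(=O)=O)CCC(=C)CC/C=C(\C)CC/C=C(\C)CCC=C(C)C
F2 | step 12 | (2S,3R,6RS,9E,13E)-1-[(tert-butyldiphenylsilyl)oxy]-2,6,10,14,18-pentamethyl-6-[(triethylsilyl)peroxy]nonadeca-9,13,17-trien-3-yl methanesulfonate | C[C@@H](CO[Si](c1ccccc1)(c1ccccc1)C(C)(C)C)[C@H](OS(C)(=O)=O)CCC(C)(OO[Si](CC)(CC)CC)CC/C=C(\C)CC/C=C(\C)CCC=C(C)C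
F3 | step 12 | (2S,3R,6RS,9E,13E)-1-[(tert-butyldiphenylsilyl)oxy]-6-hydroperoxy-2,6,10,14,18-pentamethylnonadeca-9,13,17-trien-3-yl methanesulfonate | C[C@@H](CO[Si](c1ccccc1)(c1ccccc1)C(C)(C)C)[C@H](OS(C)(=O)=O)CCC(C)(OO)CC/C=C(\C)CC/C=C(\C)CCC=C(C)C
F4 | step 12 | tert-butyl{(2S)-2-[(3S,6S)-6-methyl-6-[(3E,7E)-4,8,12-trimethyltrideca-3,7,11-trien-1-yl]-1,2-dioxan-3-yl]propoxy}diphenylsilane | C[C@@H](CO[Si](c1ccccc1)(c1ccccc1)C(C)(C)C)[C@@H]2CC[C@](C)(CC/C=C(\C)CC/C=C(\C)CCC=C(C)C)OO2
F5 | step 11 | (2S,3S,9E,13E)-1-[(tert-butyldiphenylsilyl)oxy]-2,10,14,18-tetramethyl-6-oxononadeca-9,13,17-trien-3-yl 4-nitrobenzoate | C[C@@H](CO[Si](c1ccccc1)(c1ccccc1)C(C)(C)C)[C@@H](OC(=O)c1ccc(cc1)[N+](=O)[O-])CCC(=O)CC/C=C(\C)CC/C=C(\C)CCC=C(C)C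
F6 | step 11 | (2S,3S,9E,13E)-1-[(tert-butyldiphenylsilyl)oxy]-3-hydroxy-2,10,14,18-tetramethylnonadeca-9,13,17-trien-6-one | C[C@@H](CO[Si](c1ccccc1)(c1ccccc1)C(C)(C)C)[C@@H](O)CCC(=O)CC/C=C(\C)CC/C=C(\C)CCC=C(C)C
F7 | step 11 | (2S,3R,9E,13E)-1-[(tert-butyldiphenylsilyl)oxy]-3-iodo-2,10,14,18-tetramethylnonadeca-9,13,17-trien-6-one | C[C@@H](CO[Si](c1ccccc1)(c1ccccc1)C(C)(C)C)[C@H](I)CCC(=O)CC/C=C(\C)CC/C=C(\C)CCC=C(C)C
F8 | step 11 | tert-butyl{[(2S,3R,6RS,9E,13E)-6-hydroperoxy-3-iodo-6-methoxy-2,10,14,18-tetramethylnonadeca-9,13,17-trien-1-yl]oxy}diphenylsilane | C[C@@H](CO[Si](c1ccccc1)(c1ccccc1)C(C)(C)C)[C@H](I)CCC(OC)(OO)CC/C=C(\C)CC/C=C(\C)CCC=C(C)C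
F9 | step 8 | (4R,5S)-6-[(tert-butyldiphenylsilyl)oxy]-4-hydroxy-N-methoxy-N,5-dimethylhexanamide | C[C@@H](CO[Si](c1ccccc1)(c1ccccc1)C(C)(C)C)[C@H](O)CCC(=O)N(C)OC
F10 | step 8 | (4R,5S)-6-[(tert-butyldiphenylsilyl)oxy]-N-methoxy-N,5-dimethyl-4-[(triethylsilyl)oxy]hexanamide | C[C@@H](CO[Si](c1ccccc1)(c1ccccc1)C(C)(C)C)[C@H](O[Si](CC)(CC)CC)CCC(=O)N(C)OC
F11 | step 8 | (2S,3R,9E,13E)-1-[(tert-butyldiphenylsilyl)oxy]-2,10,14,18-tetramethyl-3-[(triethylsilyl)oxy]nonadeca-9,13,17-trien-6-one | C[C@@H](CO[Si](c1ccccc1)(c1ccccc1)C(C)(C)C)[C@H](O[Si](CC)(CC)CC)CCC(=O)CC/C=C(\C)CC/C=C(\C)CCC=C(C)C
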